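**Retrosynthetic overview**
1. Feature: ring A (C4a, C5–C8, C8a) carries oxygen at C6, C7 and C8a; the ring oxygen O1 on C8a is para to the C6 hydroxyl and ortho to C4a, which bears the C4 carbonyl. This is the carbon at which the o-quinone of a 4-acylcatechol takes up a nucleophile, so O1–C8a is made last.
2. 14 ⇐ 13 (loss of the two MOM acetals on O3 and O4′) ⇐ 11 by the O1–C8a disconnection; ring C (the pyranone) is the only ring formed, rings A and B are bought.
3. 11 ⇐ 10 (desilylation) ⇐ 9 (oxidation) ⇐ 7 + 4: C2–C3 bond by a directed lithium aldol addition.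
4. 7 ⇐ 5 + a MOM-protected hydroxymethyl anion (C3–C4 bond), then oxidation of the carbinol.
5. 4 and 5 both come from 3,4-dihydroxybenzaldehyde 1 (4-O-MOM/3-O-prenyl for ring B, bis-TBS for ring A).

Key step: step 9

Remark: the target has no stereocentre, stereogenic axis or configured double bond, so it is achiral and needs no enantiocontrol; the stereocentres of 6, 9, 10 and 11 are racemic and are all erased by step 9 (11 is written as the diketone, which equilibrates with its chelated Z-enol).

**Route**

Step 1
Reactants: 1 3,4-dihydroxybenzaldehyde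
Product: 2 3-hydroxy-4-(methoxymethoxy)benzaldehyde
Conditions: MOMCl (1.05 eq), K2CO3 (1.1 eq), acetone, 0 °C → rt
Reagents that add atoms: chloromethyl methyl ether (MOMCl), COCCl
Why: Williamson-type O-alkylation of the monophenoxide, in which the 4-OH para to the formyl group is the more acidic hydroxyl and is therefore the one alkylated when one equivalent of mild base and MOMCl is used.

Step 2
Reactants: 2 3-hydroxy-4-(methoxymethoxy)benzaldehyde; 3 prenyl bromide (1-bromo-3-methylbut-2-ene)
Product: 4 4-(methoxymethoxy)-3-[(3-methylbut-2-en-1-yl)oxy]benzaldehyde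
Conditions: K2CO3, DMF, rt
Reagents that add atoms: none
Why: Williamson ether synthesis, the remaining phenoxide displacing bromide at the primary allylic carbon under carbonate conditions that favour O- over C-prenylation.

Step 3
Reactants: 1 3,4-dihydroxybenzaldehyde
Product: 5 3,4-bis[(tert-butyldimethylsilyl)oxy]benzaldehyde
Conditions: TBSCl (2.4 eq), imidazole, DMF, rt
Reagents that add atoms: tert-butyldimethylsilyl chloride (TBSCl), CC(C)(C)[Si](C)(C)Cl
Why: Standard silylation of both phenols (silyl chloride/imidazole), giving aryl silyl ethers that tolerate the organolithium, enolate and oxidation steps and are later removed by fluoride without touching MOM or prenyl ethers.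

Step 4
Reactants: 5 3,4-bis[(tert-butyldimethylsilyl)oxy]benzaldehyde
Product: 6 rac-1-{3,4-bis[(tert-butyldimethylsilyl)oxy]phenyl}-2-(methoxymethoxy)ethan-1-ol
Conditions: Bu3SnCH2OMOM (commercial), n-BuLi, THF, −78 °C; then 5, −78 °C; AcOH quench
Reagents that add atoms: tributyl[(methoxymethoxy)methyl]stannane, CCCC[Sn](CCCC)(CCCC)COCOC
Why: Tin–lithium exchange gives an α-alkoxymethyllithium (a protected hydroxymethyl anion) that undergoes 1,2-addition to the aldehyde at −78 °C faster than it attacks silicon; the new carbinol centre is racemic and is removed in step 5.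

Step 5
Reactants: 6 rac-1-{3,4-bis[(tert-butyldimethylsilyl)oxy]phenyl}-2-(methoxymethoxy)ethan-1-ol
Product: 7 1-{3,4-bis[(tert-butyldimethylsilyl)oxy]phenyl}-2-(methoxymethoxy)ethan-1-one
Conditions: Dess–Martin periodinane, CH2Cl2, 0 °C → rt
Reagents that add atoms: none
Why: Dess–Martin oxidation of a benzylic secondary alcohol to the aryl ketone under non-aqueous, nearly neutral conditions that leave the silyl ethers and the MOM acetal intact.

Step 6
Reactants: 7 1-{3,4-bis[(tert-butyldimethylsilyl)oxy]phenyl}-2-(methoxymethoxy)ethan-1-one; 4 4-(methoxymethoxy)-3-[(3-methylbut-2-en-1-yl)oxy]benzaldehyde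
Product: 9 1-{3,4-bis[(tert-butyldimethylsilyl)oxy]phenyl}-3-hydroxy-2-(methoxymethoxy)-3-{4-(methoxymethoxy)-3-[(3-methylbut-2-en-1-yl)oxy]phenyl}propan-1-one (racemic syn/anti mixture), via lithium Z-enolate 8 (not isolated)
Conditions: LiHMDS (1.05 eq), THF, −78 °C; then 4, −78 °C; AcOH quench at −78 °C
Reagents that add atoms: none
Why: Directed lithium aldol addition in which the ketone is fully converted to its chelated Z-enolate before the non-enolisable aldehyde is added, so self-condensation is excluded; the two new stereocentres form without control as a racemic syn/anti mixture, which is harmless because both are erased by step 9.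

Step 7
Reactants: 9 aldol adduct (racemic syn/anti mixture)
Product: 10 1-{3,4-bis[(tert-butyldimethylsilyl)oxy]phenyl}-2-(methoxymethoxy)-3-{4-(methoxymethoxy)-3-[(3-methylbut-2-en-1-yl)oxy]phenyl}propane-1,3-dione (racemic at C2)
Conditions: IBX (2.5 eq), EtOAc, 75 °C
Reagents that add atoms: none
Why: IBX oxidation of a β-hydroxy ketone to the 1,3-diketone, a neutral method that releases no acid and should not touch the trisubstituted alkene, the MOM acetals or the silyl ethers.

Step 8
Reactants: 10 bis-silylated 2-alkoxy-1,3-dione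
Product: 11 1-(3,4-dihydroxyphenyl)-2-(methoxymethoxy)-3-{4-(methoxymethoxy)-3-[(3-methylbut-2-en-1-yl)oxy]phenyl}propane-1,3-dione (racemic at C2)
Conditions: TBAF (2.2 eq), AcOH (2.4 eq), THF, 0 °C, Ar
Reagents that add atoms: none
Why: Fluoride desilylation of aryl silyl ethers on an acyl-substituted ring, with acetic acid buffering so that the 2-alkoxy-1,3-dione is not cleaved by retro-Claisen reaction and the catechol is not air-oxidised as its anion.

Step 9
Reactants: 11 1-(3,4-dihydroxyphenyl)-2-(methoxymethoxy)-3-{4-(methoxymethoxy)-3-[(3-methylbut-2-en-1-yl)oxy]phenyl}propane-1,3-dione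
Product: 13 6,7-dihydroxy-3-(methoxymethoxy)-2-{4-(methoxymethoxy)-3-[(3-methylbut-2-en-1-yl)oxy]phenyl}-4H-chromen-4-one, via acyl-o-quinone 12 (not isolated)
Conditions: divided cell, graphite-felt anode, Pt cathode, MeCN/0.2 M aq NaOAc–AcOH buffer (pH ≈ 5.5) 3:1, ca. +0.5 V vs Ag/AgCl (set at the foot of the catechol wave from a voltammogram of 11), 2.0 F/mol, rt, Ar; aq Na2S2O4 wash
Reagents that add atoms: none
Why: Proposed new method: anodic two-electron, two-proton oxidation turns the 4-acylcatechol ring of 11 into the 4-acyl-o-quinone 12, in which the ring carbon ortho to the acyl group and para to the former 3-hydroxyl (the future C8a) is the β-carbon of the enone running through the carbonyl para to the acyl group; acetate-assisted enolisation of the 2-alkoxy-1,3-dione towards the B-ring carbonyl lets that enol oxygen add there in conjugate fashion, and tautomerisation of the adduct restores the aromatic catechol as the 6,7-dihydroxychromone with O3 already in place. The closest known reaction type is the anodic oxidation of catechols in buffered aqueous acetonitrile with Michael trapping of the o-quinone by 1,3-dicarbonyl compounds, whose furan-closing stage is likewise an intramolecular enol-oxygen addition to an o-quinone; closure of a chromone through the acyl tether has not been shown. The pyranone ring closes in 6-exo-trig mode (O1 onto C8a of the C8a=C8 bond) and no stereocentre is formed. Chemoselectivity rests on potential, since an acylcatechol should be oxidised far below the acyl-dialkoxybenzene ring B and the trisubstituted alkene, so a potential held at the foot of the catechol wave activates ring A only, while pH 5.5 keeps the dione enolate too dilute to be oxidised itself. Regioselectivity is built into the substrate: of the two carbons ortho to the acyl group only the one remote from the quinone carbonyls is a Michael terminus, attack through C2 of the dione would need a four-membered ring, and the A-side oxygen cannot reach a ring carbon. Over-oxidation of the product catechol is limited by stopping at 2.0 F/mol in a divided cell, any quinone of 13 being returned to 13 by remaining 11 or by the dithionite wash.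

Step 10
Reactants: 13 6,7-dihydroxy-3-(methoxymethoxy)-2-{4-(methoxymethoxy)-3-[(3-methylbut-2-en-1-yl)oxy]phenyl}-4H-chromen-4-one
Product: 14 3,6,7-trihydroxy-2-{4-hydroxy-3-[(3-methylbut-2-en-1-yl)oxy]phenyl}-4H-chromen-4-one
Conditions: HCl (ca. 0.3 M) in MeOH/THF, 0 °C → rt, Ar
Reagents that add atoms: none
Why: Acid-catalysed acetal methanolysis (MOM cleavage), in which both O–CH2–OMe groups should ionise through oxocarbenium ions much faster in dilute acid at room temperature than the aryl prenyl ether ionises, so the allylic ether is kept; no stereocentre is involved.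

**Compound list**
1 | 3,4-dihydroxybenzaldehyde | O=Cc1ccc(O)c(O)c1 | starting material
2 | 3-hydroxy-4-(methoxymethoxy)benzaldehyde | COCOc1ccc(C=O)cc1O | intermediate
3 | prenyl bromide (1-bromo-3-methylbut-2-ene) | CC(C)=CCBr | starting material
4 | 4-(methoxymethoxy)-3-[(3-methylbut-2-en-1-yl)oxy]benzaldehyde | COCOc1ccc(C=O)cc1OCC=C(C)C | intermediate
5 | 3,4-bis[(tert-butyldimethylsilyl)oxy]benzaldehyde | CC(C)(C)[Si](C)(C)Oc1ccc(C=O)cc1O[Si](C)(C)C(C)(C)C | intermediate
6 | rac-1-{3,4-bis[(tert-butyldimethylsilyl)oxy]phenyl}-2-(methoxymethoxy)ethan-1-ol | COCOCC(O)c1ccc(O[Si](C)(C)C(C)(C)C)c(O[Si](C)(C)C(C)(C)C)c1 | intermediate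
7 | 1-{3,4-bis[(tert-butyldimethylsilyl)oxy]phenyl}-2-(methoxymethoxy)ethan-1-one | COCOCC(=O)c1ccc(O[Si](C)(C)C(C)(C)C)c(O[Si](C)(C)C(C)(C)C)c1 | intermediate
8 | lithium (Z)-1-{3,4-bis[(tert-butyldimethylsilyl)oxy]phenyl}-2-(methoxymethoxy)ethen-1-olate (not isolated) | [Li]O/C(=C\OCOC)c1ccc(O[Si](C)(C)C(C)(C)C)c(O[Si](C)(C)C(C)(C)C)c1 | intermediate
9 | 1-{3,4-bis[(tert-butyldimethylsilyl)oxy]phenyl}-3-hydroxy-2-(methoxymethoxy)-3-{4-(methoxymethoxy)-3-[(3-methylbut-2-en-1-yl)oxy]phenyl}propan-1-one, racemic syn/anti mixture | COCOC(C(=O)c1ccc(O[Si](C)(C)C(C)(C)C)c(O[Si](C)(C)C(C)(C)C)c1)C(O)c1ccc(OCOC)c(OCC=C(C)C)c1 | intermediate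
10 | 1-{3,4-bis[(tert-butyldimethylsilyl)oxy]phenyl}-2-(methoxymethoxy)-3-{4-(methoxymethoxy)-3-[(3-methylbut-2-en-1-yl)oxy]phenyl}propane-1,3-dione, racemic | COCOC(C(=O)c1ccc(O[Si](C)(C)C(C)(C)C)c(O[Si](C)(C)C(C)(C)C)c1)C(=O)c1ccc(OCOC)c(OCC=C(C)C)c1 | intermediate
11 | 1-(3,4-dihydroxyphenyl)-2-(methoxymethoxy)-3-{4-(methoxymethoxy)-3-[(3-methylbut-2-en-1-yl)oxy]phenyl}propane-1,3-dione, racemic, diketo form written | COCOC(C(=O)c1ccc(O)c(O)c1)C(=O)c1ccc(OCOC)c(OCC=C(C)C)c1 | intermediate
12 | 4-{2-(methoxymethoxy)-3-{4-(methoxymethoxy)-3-[(3-methylbut-2-en-1-yl)oxy]phenyl}-3-oxopropanoyl}cyclohexa-3,5-diene-1,2-dione (o-quinone of 11, not isolated) | COCOC(C(=O)C1=CC(=O)C(=O)C=C1)C(=O)c1ccc(OCOC)c(OCC=C(C)C)c1 | intermediate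
13 | 6,7-dihydroxy-3-(methoxymethoxy)-2-{4-(methoxymethoxy)-3-[(3-methylbut-2-en-1-yl)oxy]phenyl}-4H-chromen-4-one | CC(C)=CCOc1cc(-c2oc3cc(O)c(O)cc3c(=O)c2OCOC)ccc1OCOC | intermediate
14 | 3,6,7-trihydroxy-2-{4-hydroxy-3-[(3-methylbut-2-en-1-yl)oxy]phenyl}-4H-chromen-4-one (achiral) | CC(C)=CCOc1cc(-c2oc3cc(O)c(O)cc3c(=O)c2O)ccc1O | target

**Count**
Total steps: 10. Longest linear sequence: 8 steps (steps 3, 4, 5, 6, 7, 8, 9, 10 from 1).

**Steps most likely to fail**

Step 9 (the step flagged as new). The acyl-o-quinone may be captured by water, by buffer or by a second catechol molecule before the small enol fraction of the 2-alkoxy-dione closes the ring. It may also oxidise the electron-rich C2 position of its own side chain, and the product catechol may be oxidised further. The fallback uses only known chemistry and closes the pyranone from a phenol oxygen; it sets out from aldehyde 4 and comes back to the route at target 14. Commercial 2′,4′,5′-trihydroxyacetophenone (CC(=O)c1cc(O)c(O)cc1O) would be alkylated at its two non-chelated hydroxyls (MOMCl, iPr2NEt, CH2Cl2, 0 °C) to give 1-[2-hydroxy-4,5-bis(methoxymethoxy)phenyl]ethan-1-one F1. Claisen–Schmidt condensation of F1 with 4 (KOH, EtOH, rt) should give (E)-1-[2-hydroxy-4,5-bis(methoxymethoxy)phenyl]-3-{4-(methoxymethoxy)-3-[(3-methylbut-2-en-1-yl)oxy]phenyl}prop-2-en-1-one F2. Algar–Flynn–Oyamada oxidation (30% H2O2, NaOH, MeOH, 0 °C → rt) should then give 3-hydroxy-6,7-bis(methoxymethoxy)-2-{4-(methoxymethoxy)-3-[(3-methylbut-2-en-1-yl)oxy]phenyl}-4H-chromen-4-one F3. A 6′-unsubstituted chalcone is expected to give the flavonol and not the aurone, and the isolated alkene is inert to alkaline peroxide. Acid methanolysis of the three MOM groups of F3 under the conditions of step 10 leads to 14.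

Step 10. Acid ionisation of the aryl prenyl ether (loss of the prenyl group or its transfer to carbon) may compete with the slower cleavage of the 4′-aryl MOM ether. The fallback breaks the acetal C–O bonds by silyl transfer and not by protonation; it sets out from 13 and comes back at 14. Treatment of 13 with TMSOTf and 2,2′-bipyridyl (MeCN, 0 °C → rt) should exchange both methoxymethyl groups for silyl groups and silylate the catechol. This gives 3,6,7-tris[(trimethylsilyl)oxy]-2-{3-[(3-methylbut-2-en-1-yl)oxy]-4-[(trimethylsilyl)oxy]phenyl}-4H-chromen-4-one F4, which is not isolated. Stirring with MeOH/water then hydrolyses the four silyl ethers to 14 without any free strong acid.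

Step 7. Oxidation may go beyond the dione at the doubly activated C2–H, or the aldol may revert on heating, so that the dione is not obtained cleanly. The fallback forms the dione by direct C-acylation and needs no oxidation of the three-carbon chain; it sets out from 4 and the enolate 8 and comes back at 10. Pinnick oxidation of 4 (NaClO2, NaH2PO4, large excess of 2-methyl-2-butene, t-BuOH/H2O) should give 4-(methoxymethoxy)-3-[(3-methylbut-2-en-1-yl)oxy]benzoic acid F5. Carbonyldiimidazole (THF, rt) converts it into (1H-imidazol-1-yl){4-(methoxymethoxy)-3-[(3-methylbut-2-en-1-yl)oxy]phenyl}methanone F6. Addition of F6 to enolate 8 (from 7 with 2.1 eq LiHMDS, THF, −78 °C → 0 °C) is a Claisen-type C-acylation that should give 10 after acidic quench.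

**Further compounds**
F1 | step 9 | 1-[2-hydroxy-4,5-bis(methoxymethoxy)phenyl]ethan-1-one | CC(=O)c1cc(OCOC)c(OCOC)cc1O
F2 | step 9 | (E)-1-[2-hydroxy-4,5-bis(methoxymethoxy)phenyl]-3-{4-(methoxymethoxy)-3-[(3-methylbut-2-en-1-yl)oxy]phenyl}prop-2-en-1-one | COCOc1cc(O)c(C(=O)/C=C/c2ccc(OCOC)c(OCC=C(C)C)c2)cc1OCOC
F3 | step 9 | 3-hydroxy-6,7-bis(methoxymethoxy)-2-{4-(methoxymethoxy)-3-[(3-methylbut-2-en-1-yl)oxy]phenyl}-4H-chromen-4-one | COCOc1cc2oc(-c3ccc(OCOC)c(OCC=C(C)C)c3)c(O)c(=O)c2cc1OCOC
F4 | step 10 | 3,6,7-tris[(trimethylsilyl)oxy]-2-{3-[(3-methylbut-2-en-1-yl)oxy]-4-[(trimethylsilyl)oxy]phenyl}-4H-chromen-4-one | CC(C)=CCOc1cc(-c2oc3cc(O[Si](C)(C)C)c(O[Si](C)(C)C)cc3c(=O)c2O[Si](C)(C)C)ccc1O[Si](C)(C)C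
F5 | step 7 | 4-(methoxymethoxy)-3-[(3-methylbut-2-en-1-yl)oxy]benzoic acid | COCOc1ccc(C(=O)O)cc1OCC=C(C)C
F6 | step 7 | (1H-imidazol-1-yl){4-(methoxymethoxy)-3-[(3-methylbut-2-en-1-yl)oxy]phenyl}methanone | COCOc1ccc(C(=O)n2ccnc2)cc1OCC=C(C)C
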